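The target is what I reckon for each flask below, and the violet run holds 32.1% of it at 2.50 min, with 2.8% substrate left.

| setting | violet | teal | blue | summer | autumn | spring | dawn |
|---|---|---|---|---|---|---|---|
| substrate | 0.17 M | 0.17 M | 0.17 M | 0.17 M | 0.17 M (fed, over 1.5 min) | 0.17 M | 0.17 M |
| coupling partner | 2 equiv | 1.3 equiv | 3 equiv | 2.00 equiv (in portions, 5, over 1.5 min) | 2.00 equiv | 2.00 equiv | 2.00 equiv (fed, over 1.5 min) |
| free catalyst | 5 mol% | 5 mol% | 5 mol% | 5 mol% | 5 mol% | 5 mol% | 5 mol% |
| remark | run made earlier | run made earlier | run made earlier | first portion at the start, last at 1.5 min | all else is in the flask from the start; the feed brings no volume worth counting | everything together at the start | all else is in the flask from the start; the feed brings no volume worth counting |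
| time |  |  |  | 4.0 min | 4.0 min | 4.0 min | 4.0 min |

| run | time / min | target / % | substrate / % |
|---|---|---|---|
| violet | 0.200 | 3.6 | 61.5 |
| violet | 0.417 | 6.8 | 42.7 |
| violet | 1.00 | 16.7 | 20.2 |
| violet | 2.50 | 32.1 | 2.8 |
| teal | 1.33 | 17.3 | 14.0 |
| teal | 2.50 | 29.4 | 2.6 |
| teal | 4.00 | 33.5 | 0 |
| teal | 5.00 | 34.0 | 0 |
| blue | 0.667 | 12.4 | 29.0 |
| blue | 1.50 | 26.6 | 8.7 |
| blue | 3.00 | 37.3 | 0.4 |
| blue | 5.00 | 37.9 | 0 |

(each reading ± 0.5 percentage points)

- the analysis behind the earlier runs scatters by 0.5 percentage points, standard deviation

- the best flask by amount of target, in percent of the substrate charged; "all alike" if 1.5 percentage points covers them all (summer / autumn / spring / dawn / all alike)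
- amount of target at the end, in percent of the substrate charged, summer
- amount of target at the end, in percent of the substrate charged, autumn
- amount of target at the end, in percent of the substrate charged, spring
- amount of target at the end, in percent of the substrate charged, dawn

**The ceiling.** In the violet run the target grows by 0.180 min⁻¹ of the charge up to 0.200 min, then by 0.170 min⁻¹ between 0.417 min and 1.00 min, although substrate sinks to 20.2%. I call this reading the ceiling at 5 mol% and 2 equiv: over that stretch the target grows at nearly zero order in substrate. Substrate falls much faster than that at first, to 61.5% by 0.200 min. Read as second order in its own fraction, that fall gives a loss coefficient of 3.13 min⁻¹. The crossover share, the substrate fraction at which this loss equals the ceiling, is 23.3%.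

**The curves.** Spring repeats violet, so I add violet's last target and substrate and expect 34.9%. Teal ends at 34.0%, less than blue's 37.9%, so I put summer and dawn, which start short of coupling partner, under teal.

In autumn, substrate starts at zero and rises at the feed, 0.667 min⁻¹, faster than the ceiling. I reckon its line bends where feed equals ceiling plus loss, at 39.8%, above the crossover, and the straight rise meets that level at 0.597 min. Counting the ceiling from the first moment, I reckon autumn's target at 25.5% at 1.5 min. By my level, autumn's substrate then stands about where violet's stood at 0.417 min, and I reckon violet gains 28 percentage points from there. So I reckon autumn's target near 53.5%, with the ceiling counted from the first moment.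

**The forecast.** The forecast gives summer 29.5%, autumn 47%, spring 35.5%, dawn 27.5% and best autumn, holding that "Feeding substrate keeps it near 40%"; its autumn lies below mine and its spring above mine.

**The result.** The flasks give summer 30.6%, autumn 47.3%, spring 35.8% and dawn 29.8%, with autumn best.

    catalyst intermediate A → catalyst intermediate B (k = 1.30 s⁻¹)
    2 substrate → self-condensation product (k = 0.130 M⁻¹ s⁻¹)
    coupling partner + catalyst intermediate B ⇌ catalyst intermediate C (K = 3.70 M⁻¹, k = 14.0 M⁻¹ s⁻¹)
    substrate + free catalyst → catalyst intermediate A (k = 5.40 M⁻¹ s⁻¹)
    catalyst intermediate C → catalyst intermediate D (k = 0.150 s⁻¹)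
    catalyst intermediate D → free catalyst + target (k = 0.760 s⁻¹)

**Richer catalyst.** At 1.50 min autumn holds 40.6% substrate against my level of 39.8%, and 20.6% target against my 25.5%. The neighbouring flask is autumn with 20 mol% free catalyst. Taking the ceiling in step with loading, I get 0.679 min⁻¹, level with the feed of 0.667 min⁻¹, and a crossover share of 46.6%. At 4.00 min that neighbouring flask holds 7.54% self-condensation product and 92.4% target.

(The runs were generated by integration from invented constants.)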